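Remark on the chemistry: the structure string defines no sense of twist about the hindered C5–C3' biaryl bond, so the route aims at the racemate with respect to this axis.

## Analysis of the target

Target 23 is an unsymmetrical bis-naphthoquinone built from two bicyclic halves joined by a single C–C bond. In the numbering used here, the juglone half has C1=O, C2–OMe, C3–H and C4=O in its quinone ring and C5 (the link), C6–CH3, C7–H and C8–OH in its benzenoid ring, with C8–OH peri to C1=O. The naphthazarin half has C1'=O, C2'–CH3, C3' (the link) and C4'=O, plus the chelated hydroxyls C5'–OH and C8'–OH. There is no stereogenic centre; the only stereo-element is the C5–C3' axis, flanked by C6–CH3 and the peri C4 carbonyl on one side and by C2'–CH3 and the C4' carbonyl on the other. The sensitive groups are the two electrophilic, redox-active quinones, the vinylogous methyl ester at C2 (vulnerable to nucleophiles and strong Lewis acids) and three chelated peri-phenols, two of which form a base- and oxidant-sensitive naphthazarin. The synthesis is hard for three reasons: the C5–C3' bond joins two carbons that each carry two ortho substituents, the methoxy group must end up on the quinone carbon next to the carbonyl that is peri to the hydroxyl, and four oxygenated rings have to reach different oxidation levels. The strategy rests on the benzenoid ring of the naphthazarin half (C4a', C5', C6', C7', C8', C8a'): it has a local mirror plane exchanging C5'–OH with C8'–OH and C6'–H with C7'–H, so it can come from the symmetrical aryne 17. The remaining carbons C1'–C4', with the C2' methyl and the C3' aryl already attached, then map onto the 3,4-disubstituted furan 14.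

## Retrosynthetic reasoning

**23 to 22.** No skeletal bond is cut; the three O–H groups at C8, C5' and C8' are traced back to methyl ethers. These three oxygens each sit peri to a quinone carbonyl, so chelation makes them the ethers that a boron Lewis acid removes first, while the C2 methoxy lacks this six-membered chelate. The gain is that methyl is the only protecting group in the whole route. The forward step must cleave three ethers and spare the fourth.

**22 to 21.** The juglone-half quinone is traced back to its reduced, O-methylated form, a 1,2,4,8-tetramethoxynaphthalene. C1 and C4 are the only para-related methoxy pair in that ring system, so a one-electron oxidant can only produce the 2-methoxy-1,4-quinone. The quinone already present in the other half is electron-poor and should be left alone. The gain is that the juglone half travels through all organometallic steps as an inert arene.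

**21 to 18 (through 19 and 20).** One quinone oxygen of the naphthazarin half is removed and the other is reconnected as an ether bridge between C1' and C4'. In the forward direction, acid opens the bridge to the naphthols 19 and 20, and a phenol-selective oxidant then oxygenates the free para position. The cut is placed here because an oxygen bridge is exactly what a furan leaves behind, and because both naphthols give the same quinone, so the direction of opening does not matter.

**18 to 14 and 17 (from 15).** The bonds C1'–C8a' and C4'–C4a' are cut. This is the only pair of cuts in the naphthazarin half that leaves a mirror-symmetric fragment, so the forward cycloaddition has no orientation problem. Both new bonds form at the α-carbons of the furan, one atom away from the crowded C3'. Cuts at C2'–C3', C3'–C4' or in the ring around C5 would instead require bond formation at a carbon next to the axis. The forward reaction must generate 17 from 15 in the presence of 14 and make the furan, not the methoxynaphthalene rings, act as the diene.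

**14 to 8 and 11.** The C5–C3' bond is cut at the aryl–furyl stage. The partner on the C3' side is then a small five-membered ring with one ortho substituent, and neither partner carries a quinone, so a palladium-catalysed coupling of a furylmetal with the aryl chloride is realistic. Bromofuran 11 is traced to the symmetrical dibromide 9 by a single halogen–metal exchange and methylation.

**8 to 6, 5 and 3.** The four O-methyl bonds of 8 are traced to the quinone 6 (reductive methylation). The C–OMe bond at C2 of the target numbering (C3 in the numbering of 3) is traced to a C–Br bond in 5 and then to C–H in 3. The peri-hydroxyl of 3 distinguishes the two quinone carbons: dehydrobromination of 4 leaves bromine next to the hydrogen-bonded carbonyl, and substitution on the phenoxide occurs at that same carbon.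

**3 to 1 and 2.** The two aryl–carbonyl bonds of the quinone ring are cut, giving a phenol and a four-carbon diacylating agent. The chlorine of 1 sits para to the hydroxyl, blocks that position during acylation, and ends up exactly at C5, where it later serves as the coupling handle.

## Alternatives that were turned down

**Alternative 1: diene–quinone cycloaddition to build the juglone benzenoid ring.** The cut is through C4a–C5 and C8–C8a. In the forward step the silyl vinylketene acetal A1, carrying the protected naphthazarin half on its terminal carbon, adds to the bromoquinone A2; elimination of bromide and of the acetal methoxy group then aromatises the ring to A3. In its favour, the bromine dictates the orientation, the C2 methoxy and the free C8 hydroxyl arrive in the correct positions, and the juglone half is finished without any late oxidation or deprotection. On that point it is stronger than the chosen route. Against it, the di-ortho-substituted naphthyl group sits on the very diene carbon that forms the C4a–C5 bond, so the cycloaddition must create the most crowded bond of the molecule in a bimolecular step. The acetal A1 is hydrolytically labile, and making it requires a fully substituted tetramethoxynaphthalene that is functionalised at C3', homologated to an arylbutenoate and enolised, which is at least as long as the whole route to 14. In A3 the naphthazarin half must still be oxidised and demethylated in the presence of a free juglone quinone. The chosen route offers instead ring formation two atoms away from the axis and no orientation issue at all.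

**Alternative 2: single-carbon insertion into an indene.** The carbon C3' is excised, cutting C2'–C3' and C3'–C4'. In the forward step the chlorocarbene from diazirine A4 (which carries the juglone half) cyclopropanates the methoxy-substituted double bond of indene A5. The chlorocyclopropane opens with loss of chloride and of the C1' proton, expanding the five-membered ring to the naphthalene A6. This is the most convergent option: axis and ring are made in one operation, and A6 needs only one oxidation and one demethylation, a shorter end game than the chosen one. Against it, the carbene carbon is flanked by a di-ortho-substituted aryl group and must add to a tetrasubstituted enol-ether double bond, giving a cyclopropane with three adjacent fully substituted carbons. The oxidative formation of A4 from an amidine on an electron-rich ring with a free position between two methoxy groups invites ring halogenation. A5 is an acid-labile benzylic and enol ether that needs its own multi-step preparation. The chosen route gives up some convergence for a ring-forming step whose reactivity pattern is established for this substrate class.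

**Alternative 3: Michael–aldol annulation on an acylquinone.** The cut is through C4a–C5 and C6–C7. The benzylic enolate of arylacetone A7 adds to the ring carbon of acetylquinone A8 next to the acetyl group; the acetyl methyl then condenses with the side-chain ketone and the ring aromatises to the triol A9. In its favour are cheap partners, a polyketide-like logic, and a methoxy group that is already placed by A8; in material cost it is at least as good as the chosen route. Against it, A8 is a highly electrophilic acylquinone prone to redox exchange and oligomerisation. The nucleophilic carbon is a secondary benzylic centre next to a di-ortho-substituted ring, so the crowded C4a–C5 bond is again formed by a bimolecular addition, with competition from enolisation at the methyl side and from O-attack. A9 then has to be re-oxidised selectively while the other half is still a tetramethoxynaphthalene, so the clean separation of oxidation levels is lost. The chosen route instead makes the hindered biaryl bond by palladium catalysis before any quinone exists, and closes the ring by a cycloaddition that does not touch the hindered carbon.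

Key step: step 7

## Route

Step 1
Reactants: 1 4-chloro-3-methylphenol; 2 maleic anhydride
Product: 3 8-chloro-5-hydroxy-7-methyl-1,4-naphthoquinone (8-chloro-7-methyljuglone)
Conditions: AlCl3/NaCl melt, 180 °C; then aq. HCl
Reagents that add atoms: none
Why: Double Friedel–Crafts acylation of a phenol by maleic anhydride in a chloroaluminate melt; the first acylation goes ortho to the hydroxyl, the second closes the ring next to chlorine, and the para chlorine blocks the alternative site and ends up at C8, the later coupling position.

Step 2
Reactants: 3 8-chloro-5-hydroxy-7-methyl-1,4-naphthoquinone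
Product: 5 3-bromo-8-chloro-5-hydroxy-7-methyl-1,4-naphthoquinone, via trans-2,3-dibromide 4 (not isolated)
Conditions: Br2 (1.05 equiv), AcOH, rt; then NaOAc, 60 °C
Reagents that add atoms: bromine, BrBr
Why: Bromination of a quinone by addition–elimination; anti addition gives the racemic trans-dibromide 4, and HBr is lost by enolisation towards the C4 carbonyl that is hydrogen-bonded to the peri-hydroxyl, so the bromine that remains is on C3 (C2 of the target numbering), the known outcome for free juglones.

Step 3
Reactants: 5 3-bromo-8-chloro-5-hydroxy-7-methyl-1,4-naphthoquinone
Product: 6 8-chloro-5-hydroxy-3-methoxy-7-methyl-1,4-naphthoquinone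
Conditions: NaOMe (2.2 equiv), MeOH/THF, 0 °C to rt; then aq. HCl
Reagents that add atoms: sodium methoxide, C[O-].[Na+]
Why: Addition–elimination substitution of a haloquinone; in the phenoxide the C4 carbonyl is deactivated, so the C1 carbonyl is the acceptor and methoxide attacks C3, the carbon that bears bromine, which then leaves; the aryl chloride is far less activated and should survive.

Step 4
Reactants: 6 8-chloro-5-hydroxy-3-methoxy-7-methyl-1,4-naphthoquinone
Product: 8 5-chloro-1,2,4,8-tetramethoxy-6-methylnaphthalene, via hydroquinone 7 (not isolated)
Conditions: Na2S2O4, Bu4NBr, THF/H2O, rt, Ar; then KOH, Me2SO4, rt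
Reagents that add atoms: dimethyl sulfate, COS(=O)(=O)OC
Why: One-pot reductive methylation of a quinone under phase-transfer conditions; dithionite gives triol 7, whose three phenoxides are alkylated in the absence of air, and the aryl chloride and the existing methyl ether are inert.

Step 5
Reactants: 9 3,4-dibromofuran
Product: 11 3-bromo-4-methylfuran, via 3-bromo-4-lithiofuran 10 (not isolated)
Conditions: n-BuLi (1.0 equiv), Et2O, −78 °C; then MeI, −78 °C to rt
Reagents that add atoms: iodomethane, CI
Why: Bromine–lithium exchange at a furan β-position followed by alkylation; with one equivalent of n-BuLi at −78 °C only one bromine is exchanged and the 3-lithiofuran is configurationally and positionally stable at that temperature.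

Step 6
Reactants: 11 3-bromo-4-methylfuran; 8 5-chloro-1,2,4,8-tetramethoxy-6-methylnaphthalene
Product: 14 3-methyl-4-(1,2,4,8-tetramethoxy-6-methylnaphthalen-5-yl)furan, via 3-lithio-4-methylfuran 12 (not isolated), via (4-methylfuran-3-yl)zinc chloride 13 (not isolated)
Conditions: 11, n-BuLi, THF, −78 °C; ZnCl2, −78 °C to rt; then 8, Pd2(dba)3 (cat.), RuPhos (cat.), THF/NMP, 70 °C
Reagents that add atoms: none
Why: Negishi coupling; a bulky dialkylbiarylphosphine lets zerovalent palladium insert into the electron-rich, ortho-substituted C–Cl bond and promotes reductive elimination of hindered biaryls, while the furylzinc reagent tolerates the methyl ethers.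

Step 7
Reactants: 14 3-methyl-4-(1,2,4,8-tetramethoxy-6-methylnaphthalen-5-yl)furan; 15 2-bromo-1,4-dimethoxybenzene
Product: 18 rac-(1S,4R)-5,8-dimethoxy-2-methyl-3-(1,2,4,8-tetramethoxy-6-methylnaphthalen-5-yl)-1,4-dihydro-1,4-epoxynaphthalene, via aryllithium 16 (not isolated), via 3,6-dimethoxybenzyne 17 (not isolated)
Conditions: 15 (3 equiv), lithium 2,2,6,6-tetramethylpiperidide (LiTMP, 3.3 equiv, slow addition), THF, −78 °C to rt
Reagents that add atoms: none
Why: LiTMP removes the proton of 15 that lies between bromine and methoxy, aryllithium 16 loses LiBr, and the symmetrical aryne 17 adds across the two α-carbons of furan 14 in a concerted suprafacial [4+2] cycloaddition, the aryne–furan Diels–Alder reaction that is the standard entry to 1,4-epoxy-1,4-dihydronaphthalenes. The six-membered ring C1'–C2'–C3'–C4'–C4a'–C8a' is closed by this cycloaddition, both new bonds (C1'–C8a' and C4'–C4a') forming in one step, with the furan oxygen left as the 1,4-bridge. The two bridgehead stereocentres C1' and C4' are set by addition to one face of the planar furan, which fixes them cis to each other, the only geometry the oxygen bridge allows; no chiral element is present, so 18 is racemic, and any atropodiastereomers about the aryl–alkene bond are of no consequence because both bridgeheads become planar in step 8. Regioselectivity is not needed, since the two aryne carbons of 17 have identical methoxy-bearing neighbours. Chemoselectivity between the furan and the two electron-rich naphthalene rings is needed, and it is secured by the low aromatic stabilisation of furan, which makes it by far the best diene for arynes. Within the furan, the reacting α-carbons carry only hydrogen, while the bulky aryl sits on a β-carbon and is twisted out of the furan plane. Slow addition of the base to a mixture of 14 and excess 15 keeps the amide occupied with the more acidic bromoarene and limits metalation of 14.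

Step 8
Reactants: 18 rac-(1S,4R)-5,8-dimethoxy-2-methyl-3-(1,2,4,8-tetramethoxy-6-methylnaphthalen-5-yl)-1,4-dihydro-1,4-epoxynaphthalene
Product: 21 5,8-dimethoxy-2-methyl-3-(1,2,4,8-tetramethoxy-6-methylnaphthalen-5-yl)-1,4-naphthoquinone, via 2-methyl-1-naphthol 19 (not isolated), via 3-methyl-1-naphthol 20 (not isolated)
Conditions: conc. HCl (cat.), MeOH, 60 °C; evaporate; then (KSO3)2NO, KH2PO4, acetone/H2O, rt
Reagents that add atoms: potassium nitrosodisulfonate, [K+].[K+].[O]N(S(=O)(=O)[O-])S(=O)(=O)[O-]
Why: Acid-catalysed isomerisation of a 1,4-epoxynaphthalene to a 1-naphthol (ionisation of either bridgehead C–O bond to a benzylic, allylic cation and loss of the remaining bridgehead proton), then Teuber oxidation of the air-sensitive crude naphthols at their free para position; 19 and 20 differ only in which C–O bond opened and both give 21, and the nitroxyl radical oxidises phenols but not the aryl methyl ethers of the other half.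

Step 9
Reactants: 21 5,8-dimethoxy-2-methyl-3-(1,2,4,8-tetramethoxy-6-methylnaphthalen-5-yl)-1,4-naphthoquinone
Product: 22 2,8-dimethoxy-6-methyl-5-(5,8-dimethoxy-3-methyl-1,4-dioxo-1,4-dihydronaphthalen-2-yl)-1,4-naphthoquinone
Conditions: (NH4)2Ce(NO3)6 (2.5 equiv), MeCN/H2O, 0 °C
Reagents that add atoms: water, O
Why: Oxidative demethylation of a para-dimethoxyarene by tetravalent cerium; C1 and C4 are the only para-related methoxy pair of the electron-rich half, so the 2-methoxy-1,4-quinone results with the C2 and C8 ethers retained, while the dimethoxy ring of the other half is deactivated by its quinone and should not be oxidised further.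

Step 10
Reactants: 22 2,8-dimethoxy-6-methyl-5-(5,8-dimethoxy-3-methyl-1,4-dioxo-1,4-dihydronaphthalen-2-yl)-1,4-naphthoquinone
Product: 23 8-hydroxy-2-methoxy-6-methyl-5-(5,8-dihydroxy-3-methyl-1,4-dioxo-1,4-dihydronaphthalen-2-yl)-1,4-naphthoquinone (8'-hydroxy-3-methoxyisodiospyrin, racemic about the C5–C3' axis)
Conditions: BCl3 (excess), CH2Cl2, −78 to 0 °C; then H2O
Reagents that add atoms: none
Why: Chelation-controlled cleavage of peri-methoxy groups; BCl3 binds each quinone carbonyl together with the neighbouring peri ether oxygen in a six-membered chelate and chloride removes the methyl group, whereas the C2 methoxy can only form a less favourable five-membered chelate and should survive at low temperature.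

## Compound list

1 | 4-chloro-3-methylphenol | Cc1cc(O)ccc1Cl | starting material
2 | maleic anhydride | O=C1OC(=O)C=C1 | starting material
3 | 8-chloro-5-hydroxy-7-methyl-1,4-naphthoquinone | Cc1cc(O)c2c(c1Cl)C(=O)C=CC2=O | intermediate
4 | trans-2,3-dibromo-8-chloro-5-hydroxy-7-methyl-2,3-dihydro-1,4-naphthoquinone (racemic, 2R,3R enantiomer drawn) | Cc1cc(O)c2c(c1Cl)C(=O)[C@@H](Br)[C@H](Br)C2=O | intermediate
5 | 3-bromo-8-chloro-5-hydroxy-7-methyl-1,4-naphthoquinone | Cc1cc(O)c2c(c1Cl)C(=O)C=C(Br)C2=O | intermediate
6 | 8-chloro-5-hydroxy-3-methoxy-7-methyl-1,4-naphthoquinone | Cc1cc(O)c2c(c1Cl)C(=O)C=C(OC)C2=O | intermediate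
7 | 8-chloro-3-methoxy-7-methylnaphthalene-1,4,5-triol | Cc1cc(O)c2c(O)c(OC)cc(O)c2c1Cl | intermediate
8 | 5-chloro-1,2,4,8-tetramethoxy-6-methylnaphthalene | Cc1cc(OC)c2c(OC)c(OC)cc(OC)c2c1Cl | intermediate
9 | 3,4-dibromofuran | Brc1cocc1Br | starting material
10 | 3-bromo-4-lithiofuran | [Li]c1cocc1Br | intermediate
11 | 3-bromo-4-methylfuran | Cc1cocc1Br | intermediate
12 | 3-lithio-4-methylfuran | [Li]c1cocc1C | intermediate
13 | (4-methylfuran-3-yl)zinc chloride | Cl[Zn]c1cocc1C | intermediate
14 | 3-methyl-4-(1,2,4,8-tetramethoxy-6-methylnaphthalen-5-yl)furan | Cc1cocc1-c1c(C)cc(OC)c2c(OC)c(OC)cc(OC)c12 | intermediate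
15 | 2-bromo-1,4-dimethoxybenzene | COc1ccc(OC)c(Br)c1 | starting material
16 | (2-bromo-3,6-dimethoxyphenyl)lithium | COc1ccc(OC)c(Br)c1[Li] | intermediate
17 | 3,6-dimethoxybenzyne (1,4-dimethoxy-2,3-didehydrobenzene) | COC1=CC=C(OC)C#C1 | intermediate
18 | rac-(1S,4R)-5,8-dimethoxy-2-methyl-3-(1,2,4,8-tetramethoxy-6-methylnaphthalen-5-yl)-1,4-dihydro-1,4-epoxynaphthalene (bridgeheads cis, one enantiomer drawn) | COc1ccc(OC)c2c1[C@H]1O[C@@H]2C(-c2c(C)cc(OC)c3c(OC)c(OC)cc(OC)c23)=C1C | intermediate
19 | 5,8-dimethoxy-2-methyl-3-(1,2,4,8-tetramethoxy-6-methylnaphthalen-5-yl)naphthalen-1-ol | COc1ccc(OC)c2c(O)c(C)c(-c3c(C)cc(OC)c4c(OC)c(OC)cc(OC)c34)cc12 | intermediate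
20 | 5,8-dimethoxy-3-methyl-2-(1,2,4,8-tetramethoxy-6-methylnaphthalen-5-yl)naphthalen-1-ol | COc1ccc(OC)c2c(O)c(-c3c(C)cc(OC)c4c(OC)c(OC)cc(OC)c34)c(C)cc12 | intermediate
21 | 5,8-dimethoxy-2-methyl-3-(1,2,4,8-tetramethoxy-6-methylnaphthalen-5-yl)-1,4-naphthoquinone | CC1=C(-c3c(C)cc(OC)c4c(OC)c(OC)cc(OC)c34)C(=O)c2c(OC)ccc(OC)c2C1=O | intermediate
22 | 2,8-dimethoxy-6-methyl-5-(5,8-dimethoxy-3-methyl-1,4-dioxo-1,4-dihydronaphthalen-2-yl)-1,4-naphthoquinone | COC1=CC(=O)c2c(C3=C(C)C(=O)c4c(OC)ccc(OC)c4C3=O)c(C)cc(OC)c2C1=O | intermediate
23 | 8-hydroxy-2-methoxy-6-methyl-5-(5,8-dihydroxy-3-methyl-1,4-dioxo-1,4-dihydronaphthalen-2-yl)-1,4-naphthoquinone (8'-hydroxy-3-methoxyisodiospyrin) | COC1=CC(=O)c2c(C3=C(C)C(=O)c4c(O)ccc(O)c4C3=O)c(C)cc(O)c2C1=O | target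

## Step count and least certain steps

Total step count: 10. Longest linear sequence: 9 steps (steps 1 to 4 and 6 to 10); step 5 is a one-step side branch.

**Step 7 (key step).** The most likely failure is unproductive consumption of the aryne while the valuable furan 14 stays unconverted. The aryne can be intercepted by the amide, by the liberated amine or by aryllithium 16. The amide can also metalate 14 at a furan α-position or at the ring position between two methoxy groups, and the resulting aryllithium would then arylate instead of cycloadding. Steric retardation by the twisted aryl group is a lesser concern. The fallback generates the aryne without any strong base. It sets out from 14 and comes back at 18. Commercial 2,5-dimethoxyphenol is converted with isopropyl isocyanate into 2,5-dimethoxyphenyl N-isopropylcarbamate F1. Carbamate-directed ortho-lithiation (in situ N-silylation with TMSOTf/TMEDA, then n-BuLi at −78 °C) and quenching with TMSCl place silicon between the carbamate and the methoxy group, giving 3,6-dimethoxy-2-(trimethylsilyl)phenyl N-isopropylcarbamate F2. Cleavage of the carbamate with DBU/Et2NH and triflation of the phenoxide with PhNTf2 give 3,6-dimethoxy-2-(trimethylsilyl)phenyl trifluoromethanesulfonate F3. Treatment of 14 and F3 with CsF in MeCN at room temperature releases 17 under neutral conditions, and it should be trapped by the furan to give 18.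

**Step 6.** The likely failure is slow oxidative addition into the electron-rich, doubly flanked C–Cl bond combined with slow transmetalation of the ortho-methylated furylzinc, so that protodemetalation of 13 wins. The fallback builds the furan ring instead of coupling it. It sets out from 8 and comes back at 14. A copper-free Sonogashira coupling of 8 with propyne (PdCl2(MeCN)2, XPhos, Cs2CO3, MeCN, sealed tube) gives the sterically slim alkyne 1,2,4,8-tetramethoxy-6-methyl-5-(prop-1-yn-1-yl)naphthalene F4. Heating F4 with 4-phenyloxazole at about 220 °C gives the bridged cycloadduct 6-methyl-3-phenyl-5-(1,2,4,8-tetramethoxy-6-methylnaphthalen-5-yl)-7-oxa-2-azabicyclo[2.2.1]hepta-2,5-diene F5 (either orientation serves), which loses benzonitrile by cycloreversion to give 14.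

**Step 10.** The likely failure is loss of selectivity between the peri ethers and the vinylogous ester: if the naphthazarin ethers need warming to be cleaved, the C2 methyl group may be lost as well. The fallback gives up selectivity and restores the methoxy group afterwards. It sets out from 22 and comes back at 23. Excess BBr3 in CH2Cl2 cleaves all four ethers to 2,8-dihydroxy-6-methyl-5-(5,8-dihydroxy-3-methyl-1,4-dioxo-1,4-dihydronaphthalen-2-yl)-1,4-naphthoquinone F6. The C2 hydroxyl of F6 is a vinylogous carboxylic acid and should be re-esterified by HCl in methanol at reflux, conditions under which the chelated peri-phenols do not react, to give 23.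

**Step 2.** The likely failure is dehydrobromination of 4 in the opposite sense, or competing bromination of the benzenoid ring ortho to the phenol, either of which would put the methoxy group in the wrong place two steps later. The fallback sets the position by nucleophilic addition to the O-methylated quinone, where the regiochemical preference is reversed in the desired direction. It sets out from 3 and comes back at 8. Methylation of 3 (MeI, Ag2O) gives 8-chloro-5-methoxy-7-methyl-1,4-naphthoquinone F7, in which the peri methoxy group deactivates the C4 carbonyl. Dimethylamine then adds at C3, and air oxidation gives 8-chloro-3-(dimethylamino)-5-methoxy-7-methyl-1,4-naphthoquinone F8. Aqueous HCl in dioxane hydrolyses the vinylogous amide to 8-chloro-3-hydroxy-5-methoxy-7-methyl-1,4-naphthoquinone F9, and the reductive methylation conditions of step 4 convert F9 into 8.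

## Further compounds

F1 | step 7 | 2,5-dimethoxyphenyl N-isopropylcarbamate | COc1ccc(OC)c(OC(=O)NC(C)C)c1
F2 | step 7 | 3,6-dimethoxy-2-(trimethylsilyl)phenyl N-isopropylcarbamate | COc1ccc(OC)c(OC(=O)NC(C)C)c1[Si](C)(C)C
F3 | step 7 | 3,6-dimethoxy-2-(trimethylsilyl)phenyl trifluoromethanesulfonate | COc1ccc(OC)c(OS(=O)(=O)C(F)(F)F)c1[Si](C)(C)C
F4 | step 6 | 1,2,4,8-tetramethoxy-6-methyl-5-(prop-1-yn-1-yl)naphthalene | CC#Cc1c(C)cc(OC)c2c(OC)c(OC)cc(OC)c12
F5 | step 6 | 6-methyl-3-phenyl-5-(1,2,4,8-tetramethoxy-6-methylnaphthalen-5-yl)-7-oxa-2-azabicyclo[2.2.1]hepta-2,5-diene (racemic, one enantiomer drawn) | c1ccccc1C2=N[C@H]3O[C@@H]2C(-c2c(C)cc(OC)c4c(OC)c(OC)cc(OC)c24)=C3C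
F6 | step 10 | 2,8-dihydroxy-6-methyl-5-(5,8-dihydroxy-3-methyl-1,4-dioxo-1,4-dihydronaphthalen-2-yl)-1,4-naphthoquinone | OC1=CC(=O)c2c(C3=C(C)C(=O)c4c(O)ccc(O)c4C3=O)c(C)cc(O)c2C1=O
F7 | step 2 | 8-chloro-5-methoxy-7-methyl-1,4-naphthoquinone | Cc1cc(OC)c2c(c1Cl)C(=O)C=CC2=O
F8 | step 2 | 8-chloro-3-(dimethylamino)-5-methoxy-7-methyl-1,4-naphthoquinone | Cc1cc(OC)c2c(c1Cl)C(=O)C=C(N(C)C)C2=O
F9 | step 2 | 8-chloro-3-hydroxy-5-methoxy-7-methyl-1,4-naphthoquinone | Cc1cc(OC)c2c(c1Cl)C(=O)C=C(O)C2=O
A1 | alternative 1 | (1Z,3E)-1-methoxy-3-methyl-4-(1,4,5,8-tetramethoxy-3-methylnaphthalen-2-yl)-1-(trimethylsilyloxy)buta-1,3-diene | CO/C(O[Si](C)(C)C)=C/C(C)=C/c1c(C)c(OC)c2c(OC)ccc(OC)c2c1OC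
A2 | alternative 1 | 2-bromo-6-methoxy-1,4-benzoquinone | COC1=CC(=O)C=C(Br)C1=O
A3 | alternative 1 | 8-hydroxy-2-methoxy-6-methyl-5-(1,4,5,8-tetramethoxy-3-methylnaphthalen-2-yl)-1,4-naphthoquinone | COC1=CC(=O)c2c(-c3c(C)c(OC)c4c(OC)ccc(OC)c4c3OC)c(C)cc(O)c2C1=O
A4 | alternative 2 | 3-chloro-3-(1,2,4,8-tetramethoxy-6-methylnaphthalen-5-yl)-3H-diazirine | ClC1(N=N1)c1c(C)cc(OC)c2c(OC)c(OC)cc(OC)c12
A5 | alternative 2 | 1,3,4,7-tetramethoxy-2-methyl-1H-indene (racemic, one enantiomer drawn) | CO[C@H]1C(C)=C(OC)c2c(OC)ccc(OC)c12
A6 | alternative 2 | 1,2,4,5,8-pentamethoxy-7-methyl... octamethyl ether: 1,2,4,8-tetramethoxy-6-methyl-5-(1,4,5,8-tetramethoxy-3-methylnaphthalen-2-yl)naphthalene | COc1cc(OC)c2c(-c3c(C)c(OC)c4c(OC)ccc(OC)c4c3OC)c(C)cc(OC)c2c1OC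
A7 | alternative 3 | 1-(1,4,5,8-tetramethoxy-3-methylnaphthalen-2-yl)propan-2-one | CC(=O)Cc1c(C)c(OC)c2c(OC)ccc(OC)c2c1OC
A8 | alternative 3 | 2-acetyl-6-methoxy-1,4-benzoquinone | CC(=O)C1=CC(=O)C=C(OC)C1=O
A9 | alternative 3 | 2-methoxy-6-methyl-5-(1,4,5,8-tetramethoxy-3-methylnaphthalen-2-yl)naphthalene-1,4,8-triol | COc1cc(O)c2c(-c3c(C)c(OC)c4c(OC)ccc(OC)c4c3OC)c(C)cc(O)c2c1O
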